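**Retrosynthetic overview**

1. Numbering: C1–C9 as in the bicyclo[3.3.1]nonane core (C1 carries benzoyl, C2/C4/C9 are the ketones, C3 and C5 the other quaternary carbons, C6 CH2, C7 CH, C8 CMe2); C10 (CH2) and C11 (CH) bridge C7 to C3; C12 is the CMe2–O carbon on C11; C13/C14/C15 are CH2, CH–O and CMe2OH of the C3 side chain. Ring A = C1–C2–C3–C4–C5–C9, ring B = C1–C8–C7–C6–C5–C9, ring C = the seven-membered ring C3–C4–C5–C6–C7–C10–C11.
2. The 1,2-dioxepane and the tertiary alcohol come last: cobalt-mediated hydroperoxysilylation of a C11 isopropenyl group, closure of the peroxyl radical onto the C3 prenyl group (O–C14), second O2 capture. Before that, benzoyl at C1 and geranyl at C5 are introduced by bridgehead carbanion chemistry.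
3. The cage (ring B) is closed by C1–C8 alkylation: a tertiary C8 cation released from a silyl ether on C7 is captured by the enol ether carbon C1 of a bicyclo[4.3.1]decane (rings A and C).
4. That bicycle comes from a cis-fused diketene adduct of a cyclohexanone (ring C3–C4–C6–C7–C10–C11) by an oxidative 1,2-shift of C6 from C4 to C5, which enlarges the six-membered ring to ring C. Enabling feature: the C4 ketone of ring C sits next to C5, the γ-carbon of the C2–C1–C9 1,3-diketone of ring A, so that as a C4 carbinol it can push C6 onto C5 once C1 carries a hypervalent iodine leaving group.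
5. The cyclohexanone comes from cyclohex-2-en-1-one: α′-allylation, rhodium-catalysed asymmetric 1,4-addition (C7), conjugate addition of an isopropenyl cuprate (C11), enolate acylation (C3). Ring order: carbocycle C3–C4–C6–C7–C10–C11, ring A, ring expansion to ring C, ring B, dioxepane.

Key step: step 9

Remark: the O-methylation in step 10 is assumed to occur at the less hindered oxygen on C9; the C2-methoxy isomer would behave alike in steps 11 and 12 and converge at 20. Prenyl = 3-methylbut-2-en-1-yl, geranyl = (2E)-3,7-dimethylocta-2,6-dien-1-yl, isopropenyl = prop-1-en-2-yl; carbon labels in the Why lines are those of the target.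

**Step 1**
Reactants: 1 cyclohex-2-en-1-one; 2 allyl bromide
Product: 3 6-(prop-2-en-1-yl)cyclohex-2-en-1-one (racemic)
Conditions: LDA (LiN(i-Pr)2), THF, −78 °C; then 2, −78 to 0 °C
Reagents that add atoms: allyl bromide, C=CCBr
Why: Kinetic deprotonation gives the cross-conjugated α′-enolate, which is C-alkylated by the allylic bromide (enolate alkylation); the new centre is racemic and is erased again in step 3.

**Step 2**
Reactants: 3 6-(prop-2-en-1-yl)cyclohex-2-en-1-one; 4 4,4,5,5-tetramethyl-2-(prop-1-en-2-yl)-1,3,2-dioxaborolane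
Product: 5 (5S)-2-(prop-2-en-1-yl)-5-(prop-1-en-2-yl)cyclohexan-1-one (both C2 epimers)
Conditions: [RhCl(cod)]2 (cat.), (S)-BINAP, aq. KOH (cat.), 1,4-dioxane, 50 °C
Reagents that add atoms: 4,4,5,5-tetramethyl-2-(prop-1-en-2-yl)-1,3,2-dioxaborolane, CC(=C)B1OC(C)(C)C(C)(C)O1
Why: Rhodium-catalysed asymmetric 1,4-addition of an alkenylboron reagent (Hayashi–Miyaura reaction): the (S)-BINAP-bound isopropenylrhodium species adds to the enone face that gives (S)-3-substituted cyclohexanones from cyclohex-2-en-1-one, so C7 is set under catalyst control whichever the configuration at the remote allyl-bearing carbon.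

**Step 3**
Reactants: 5 (5S)-2-(prop-2-en-1-yl)-5-(prop-1-en-2-yl)cyclohexan-1-one
Product: 7 (5S)-2-(prop-2-en-1-yl)-5-(prop-1-en-2-yl)cyclohex-2-en-1-one, via trimethylsilyl enol ether 6 (not isolated)
Conditions: TMSCl, NaI, Et3N, MeCN, rt; then Pd(OAc)2, MeCN, rt
Reagents that add atoms: none
Why: Equilibrating silylation with TMSI formed in the flask gives the more highly substituted silyl enol ether, whose palladium enolate undergoes β-hydride elimination into the ring (Saegusa–Ito oxidation), which removes the stray stereocentre and leaves C7 untouched.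

**Step 4**
Reactants: 7 (5S)-2-(prop-2-en-1-yl)-5-(prop-1-en-2-yl)cyclohex-2-en-1-one
Product: 8 (5S)-5-(2-hydroxypropan-2-yl)-2-(prop-2-en-1-yl)cyclohex-2-en-1-one
Conditions: 50% aq. H2SO4, 0 °C to rt
Reagents that add atoms: water, O
Why: Acid-catalysed Markovnikov hydration through the tertiary cation of the 1,1-disubstituted isopropenyl group, the reaction that turns carvone into its hydrate; the monosubstituted allyl and the electron-poor enone double bonds are not protonated and no stereocentre is touched.

**Step 5**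
Reactants: 8 (5S)-5-(2-hydroxypropan-2-yl)-2-(prop-2-en-1-yl)cyclohex-2-en-1-one
Product: 9 (5S)-2-(prop-2-en-1-yl)-5-{2-[(triethylsilyl)oxy]propan-2-yl}cyclohex-2-en-1-one
Conditions: TESOTf, 2,6-lutidine, CH2Cl2, −78 to 0 °C
Reagents that add atoms: triethylsilyl trifluoromethanesulfonate, CC[Si](CC)(CC)OS(=O)(=O)C(F)(F)F
Why: Silyl ether formation with a silyl triflate and a hindered pyridine base masks the tertiary alcohol for the organometallic steps and prepares it as the leaving group at C8.

**Step 6**
Reactants: 9 (5S)-2-(prop-2-en-1-yl)-5-{2-[(triethylsilyl)oxy]propan-2-yl}cyclohex-2-en-1-one; 10 2-methylbut-2-ene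
Product: 11 (5S)-2-(3-methylbut-2-en-1-yl)-5-{2-[(triethylsilyl)oxy]propan-2-yl}cyclohex-2-en-1-one
Conditions: second-generation Grubbs catalyst RuCl2(=CHPh)(H2IMes)(PCy3) (cat.), 10 (excess), CH2Cl2, 40 °C
Reagents that add atoms: 2-methylbut-2-ene, CC=C(C)C
Why: Olefin cross-metathesis of the terminal allyl group with 2-methylbut-2-ene installs the prenyl group, the trisubstituted, electron-poor enone double bond being inert to the ruthenium carbene.

**Step 7**
Reactants: 11 (5S)-2-(3-methylbut-2-en-1-yl)-5-{2-[(triethylsilyl)oxy]propan-2-yl}cyclohex-2-en-1-one; 12 isopropenylmagnesium bromide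
Product: 13 trimethyl{[(3R,5S)-2-(3-methylbut-2-en-1-yl)-3-(prop-1-en-2-yl)-5-{2-[(triethylsilyl)oxy]propan-2-yl}cyclohex-1-en-1-yl]oxy}silane (3,5-trans)
Conditions: 12, CuBr·SMe2 (cat.), TMSCl, THF, −78 °C
Reagents that add atoms: isopropenylmagnesium bromide, CC(=C)[Mg]Br; chlorotrimethylsilane, C[Si](C)(C)Cl
Why: Copper-catalysed, TMSCl-accelerated conjugate addition of the Grignard reagent occurs axially on the face anti to the C7 side chain, as with other 5-substituted cyclohex-2-enones, so that C11 is set trans to C7, and the enolate is trapped regiospecifically as the tetrasubstituted silyl enol ether.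

**Step 8**
Reactants: 13 silyl enol ether; 14 diketene (4-methylideneoxetan-2-one)
Product: 15 cis-fused 8a-hydroxy-4a-prenyl-5-isopropenyl-7-{2-[(triethylsilyl)oxy]propan-2-yl}-4a,5,6,7,8,8a-hexahydronaphthalene-2,4(1H,3H)-dione (8a-OH and 4a-prenyl cis; 5-isopropenyl cis to prenyl and trans to the C7 side chain)
Conditions: MeLi, THF, 0 °C; then 14, −78 to −40 °C; then H2O
Reagents that add atoms: diketene, C=C1CC(=O)O1
Why: MeLi releases the lithium enolate, which is C-acylated by diketene on the face anti to the neighbouring isopropenyl group (this sets C3), and the terminal enolate of the new acetoacetyl chain adds to the C4 ketone in an intramolecular aldol reaction to give the cis-fused hydroxy dione (diketene annulation).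

**Step 9**
Reactants: 15 cis-fused hydroxy dione
Product: 16 1-prenyl-2-isopropenyl-4-{2-[(triethylsilyl)oxy]propan-2-yl}bicyclo[4.3.1]decane-7,9,10-trione (isopropenyl on the face of the seven-membered ring opposite to the three-carbon diketone bridge, silyloxypropyl group on the same face as that bridge)
Conditions: KOH, MeOH, 0 °C; then PhI(OAc)2, 0 °C to rt
Reagents that add atoms: none
Why: KOH turns the 1,3-dione into its enolate, trivalent iodine binds at C1, and after enolisation of C9 towards C5 the C4 alkoxide pushes the C4–C6 bond onto C5 while iodobenzene leaves in a vinylogous (SN2′) sense. The closest known reaction type is the hypervalent-iodine-mediated oxidative 1,2-alkyl shift (a semipinacol, α-ketol-type ring expansion) that turns diketene-annulated cyclopentanones into bicyclo[3.3.1]nonane-triones. No ring is closed by a new ring-forming attack: the six-membered ring C3–C4–C6–C7–C10–C11 is enlarged to the seven-membered ring C by insertion of C5 between C4 and C6, which converts the fused decalin into the bridged bicyclo[4.3.1]decane and regenerates the C4 ketone. The only new stereocentre, C5, is set by the ring fusion, because C6 moves suprafacially to the face of C5 on which it already lies, so the one-carbon C4 bridge can only be cis. The selectivity needed is migration of C6 and not of the ring-fusion carbon C3: in the cis-fused adduct the C4–C6 bond is axial on ring A and parallel to the enol π system, whereas the C4–C3 bond lies in the ring plane and C3 is an electron-poor, acyl-substituted carbon.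

**Step 10**
Reactants: 16 bicyclic trione
Product: 17 7-methoxy-1-prenyl-2-isopropenyl-4-{2-[(triethylsilyl)oxy]propan-2-yl}bicyclo[4.3.1]dec-7-ene-9,10-dione
Conditions: CH2N2, Et2O, 0 °C
Reagents that add atoms: diazomethane, C=[N+]=[N-]
Why: Diazomethane O-methylates the acidic enol of the C2/C9 1,3-diketone, at the less hindered oxygen on C9, to give the vinylogous ester (enol ether formation), while the bridgehead C5–H between C4 and C9 cannot enolise and no stereocentre is affected.

**Step 11**
Reactants: 17 vinylogous methyl ester; 18 geranyl bromide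
Product: 19 6-geranyl-7-methoxy-1-prenyl-2-isopropenyl-4-{2-[(triethylsilyl)oxy]propan-2-yl}bicyclo[4.3.1]dec-7-ene-9,10-dione
Conditions: LDA (LiN(i-Pr)2), THF, −78 °C; then 18, −78 to 0 °C
Reagents that add atoms: geranyl bromide, CC(C)=CCC/C(C)=C/CBr
Why: LDA removes the only acidic hydrogen left, the bridgehead C5–H that is α to the C4 ketone and vinylogously activated by the C2 carbonyl group, and the enolate is alkylated by the allylic bromide (bridgehead enolate alkylation), the configuration at C5 being dictated by the bicyclic frame.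

**Step 12**
Reactants: 19 geranylated vinylogous ester
Product: 20 homoadamantane-2,4,9-trione cage (C1–C8 bond formed; C1–H, C3 prenyl, C5 geranyl, C8 gem-dimethyl, C11 isopropenyl)
Conditions: TMSOTf, 2,6-di-tert-butyl-4-methylpyridine, CH2Cl2, −78 to 0 °C; then H2O
Reagents that add atoms: water, O
Why: TMSOTf ionises the tertiary silyl ether to the C8 cation, which lies over ring A on the face of ring C that carries the diketone bridge and is captured by the nucleophilic enol ether carbon C1 (Mukaiyama-type SN1 tert-alkylation of an enol ether, closing ring B and the cage), the O-methyl oxocarbenium ion being hydrolysed to the C9 ketone on work-up; C1 is fixed by the cage, and the buffered, proton-free medium spares the isopropenyl, prenyl and geranyl groups.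

**Step 13**
Reactants: 20 cage trione; 21 benzoyl chloride
Product: 22 1-benzoyl cage trione (C3 prenyl, C5 geranyl, C11 isopropenyl)
Conditions: LiTMP (lithium 2,2,6,6-tetramethylpiperidide), THF, −78 °C; then 21
Reagents that add atoms: benzoyl chloride, O=C(Cl)c1ccccc1
Why: LiTMP removes the single remaining acidic hydrogen, the bridgehead C1–H between the C2 and C9 carbonyl groups, and the pyramidal carbanion is acylated by benzoyl chloride with the retention that the cage enforces (bridgehead lithiation–acylation).

**Step 14**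
Reactants: 22 1-benzoyl cage trione
Product: 23 1,2-dioxepane-fused cage carrying a triethylsilylperoxy group on C15 (target with OOSiEt3 in place of OH)
Conditions: Co(acac)2 (cat.), O2 (1 atm), Et3SiH, 1,2-dichloroethane, rt
Reagents that add atoms: dioxygen, O=O; triethylsilane, CC[SiH](CC)CC
Why: Hydrogen atom transfer from a cobalt hydride to the 1,1-disubstituted isopropenyl group (which reacts before the trisubstituted prenyl and geranyl double bonds) gives the tertiary C12 radical, O2 capture gives a peroxyl radical that adds 7-exo-trig to the CH terminus (C14) of the neighbouring C3 prenyl group, and the new tertiary radical takes up a second O2 and is silylated (Mukaiyama–Isayama hydroperoxysilylation with peroxyl radical cyclisation); C14 is set by a chair-like transition state that keeps the dimethylcarbinyl terminus pseudo-equatorial on the forming dioxepane.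

**Step 15**
Reactants: 23 silyl peroxide
Product: 25 target CNP0148771.1, via hydroperoxide 24 (not isolated)
Conditions: HCl (cat.), MeOH, 0 °C; then PPh3, 0 °C to rt
Reagents that add atoms: none
Why: Acidic methanolysis frees the hydroperoxide from the labile silyl peroxide and triphenylphosphine reduces the hydroperoxide far faster than the dialkyl peroxide (chemoselective phosphine reduction of a hydroperoxide), leaving the 1,2-dioxepane and all stereocentres intact.

**Compound list**

1 | cyclohex-2-en-1-one | O=C1C=CCCC1 | starting material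
2 | allyl bromide (3-bromoprop-1-ene) | C=CCBr | starting material
3 | 6-(prop-2-en-1-yl)cyclohex-2-en-1-one (racemic) | O=C1C=CCCC1CC=C | intermediate
4 | 4,4,5,5-tetramethyl-2-(prop-1-en-2-yl)-1,3,2-dioxaborolane | CC(=C)B1OC(C)(C)C(C)(C)O1 | starting material
5 | (5S)-2-(prop-2-en-1-yl)-5-(prop-1-en-2-yl)cyclohexan-1-one (both C2 epimers) | O=C1C[C@@H](C(C)=C)CCC1CC=C | intermediate
6 | {[(5S)-2-(prop-2-en-1-yl)-5-(prop-1-en-2-yl)cyclohex-1-en-1-yl]oxy}trimethylsilane (not isolated) | C=CCC1=C(O[Si](C)(C)C)C[C@@H](C(C)=C)CC1 | intermediate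
7 | (5S)-2-(prop-2-en-1-yl)-5-(prop-1-en-2-yl)cyclohex-2-en-1-one | O=C1C[C@@H](C(C)=C)CC=C1CC=C | intermediate
8 | (5S)-5-(2-hydroxypropan-2-yl)-2-(prop-2-en-1-yl)cyclohex-2-en-1-one | O=C1C[C@@H](C(C)(C)O)CC=C1CC=C | intermediate
9 | (5S)-2-(prop-2-en-1-yl)-5-{2-[(triethylsilyl)oxy]propan-2-yl}cyclohex-2-en-1-one | O=C1C[C@@H](C(C)(C)O[Si](CC)(CC)CC)CC=C1CC=C | intermediate
10 | 2-methylbut-2-ene | CC=C(C)C | starting material
11 | (5S)-2-(3-methylbut-2-en-1-yl)-5-{2-[(triethylsilyl)oxy]propan-2-yl}cyclohex-2-en-1-one | O=C1C[C@@H](C(C)(C)O[Si](CC)(CC)CC)CC=C1CC=C(C)C | intermediate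
12 | isopropenylmagnesium bromide | CC(=C)[Mg]Br | starting material
13 | trimethyl{[(3R,5S)-2-(3-methylbut-2-en-1-yl)-3-(prop-1-en-2-yl)-5-{2-[(triethylsilyl)oxy]propan-2-yl}cyclohex-1-en-1-yl]oxy}silane | C[Si](C)(C)OC1=C(CC=C(C)C)[C@@H](C(C)=C)C[C@H](C(C)(C)O[Si](CC)(CC)CC)C1 | intermediate
14 | diketene (4-methylideneoxetan-2-one) | C=C1CC(=O)O1 | starting material
15 | cis-fused 8a-hydroxy-4a-prenyl-5-isopropenyl-7-{2-[(triethylsilyl)oxy]propan-2-yl}-4a,5,6,7,8,8a-hexahydronaphthalene-2,4(1H,3H)-dione | O[C@@]12CC(=O)CC(=O)[C@]1(CC=C(C)C)[C@@H](C(C)=C)C[C@H](C(C)(C)O[Si](CC)(CC)CC)C2 | intermediate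
16 | 1-prenyl-2-isopropenyl-4-{2-[(triethylsilyl)oxy]propan-2-yl}bicyclo[4.3.1]decane-7,9,10-trione | O=C1CC(=O)[C@]2(CC=C(C)C)[C@@H](C(C)=C)C[C@H](C(C)(C)O[Si](CC)(CC)CC)C[C@H]1C2=O | intermediate
17 | 7-methoxy-1-prenyl-2-isopropenyl-4-{2-[(triethylsilyl)oxy]propan-2-yl}bicyclo[4.3.1]dec-7-ene-9,10-dione | COC1=CC(=O)[C@]2(CC=C(C)C)[C@@H](C(C)=C)C[C@H](C(C)(C)O[Si](CC)(CC)CC)C[C@H]1C2=O | intermediate
18 | geranyl bromide ((2E)-1-bromo-3,7-dimethylocta-2,6-diene) | CC(C)=CCC/C(C)=C/CBr | starting material
19 | 6-geranyl-7-methoxy-1-prenyl-2-isopropenyl-4-{2-[(triethylsilyl)oxy]propan-2-yl}bicyclo[4.3.1]dec-7-ene-9,10-dione | COC1=CC(=O)[C@]2(CC=C(C)C)[C@@H](C(C)=C)C[C@H](C(C)(C)O[Si](CC)(CC)CC)C[C@@]1(C/C=C(C)/CCC=C(C)C)C2=O | intermediate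
20 | homoadamantane-2,4,9-trione cage (C1–H, C3 prenyl, C5 geranyl, C8 gem-dimethyl, C11 isopropenyl) | CC(C)=CCC/C(C)=C/C[C@]12C[C@@H]3C[C@H](C(C)=C)[C@](CC=C(C)C)(C1=O)C(=O)[C@H](C2=O)C3(C)C | intermediate
21 | benzoyl chloride | O=C(Cl)c1ccccc1 | starting material
22 | 1-benzoyl homoadamantane-2,4,9-trione cage (C3 prenyl, C5 geranyl, C11 isopropenyl) | CC(C)=CCC/C(C)=C/C[C@]12C[C@@H]3C[C@H](C(C)=C)[C@](CC=C(C)C)(C1=O)C(=O)[C@](C(=O)c1ccccc1)(C2=O)C3(C)C | intermediate
23 | dioxepane-fused cage with C15 triethylsilylperoxy group | CC(C)=CCC/C(C)=C/C[C@]12C[C@@H]3C[C@@H]4C(C)(C)OO[C@H](C(C)(C)OO[Si](CC)(CC)CC)C[C@@]4(C1=O)C(=O)[C@](C(=O)c1ccccc1)(C2=O)C3(C)C | intermediate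
24 | dioxepane-fused cage with C15 hydroperoxide (not isolated) | CC(C)=CCC/C(C)=C/C[C@]12C[C@@H]3C[C@@H]4C(C)(C)OO[C@H](C(C)(C)OO)C[C@@]4(C1=O)C(=O)[C@](C(=O)c1ccccc1)(C2=O)C3(C)C | intermediate
25 | CNP0148771.1 (1-benzoyl-5-geranyl homoadamantane-2,4,9-trione with the 1,2-dioxepane C11–C12(Me2)–O–O–C14H(CMe2OH)–C13H2–C3) | CC(C)=CCC/C(C)=C/C[C@]12C[C@@H]3C[C@@H]4C(C)(C)OO[C@H](C(C)(C)O)C[C@@]4(C1=O)C(=O)[C@](C(=O)c1ccccc1)(C2=O)C3(C)C | target

**Step count and risks**

Total step count: 15. Longest linear sequence: 15 steps (from cyclohex-2-en-1-one).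

Steps most likely to fail:

Step 12 (cage closure). The C8 cation may lose a proton to an isopropenyl or isopropylidene group, or be taken up by a carbonyl oxygen, faster than it forms the hindered C1–C8 bond. Fallback: from 19, the silyl ether is cleaved with fluoride (TBAF) to the tertiary alcohol F4, which is dehydrated with the Burgess reagent to the C7 isopropenyl compound F5. Dilute aqueous HCl in THF then hydrolyses the enol ether to the free 1,3-diketone F6. Heating F6 in mesitylene should bring about a thermal Conia-ene reaction, in which the enol adds across the isopropenyl group (C1 to C8, enol hydrogen to the CH2 terminus) without a free cation. This returns to the route at 20.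

Step 9 (key ring expansion). The 1,2-shift may not compete with simple α-oxidation of the dione or retro-aldol opening of the adduct, or the ring-fusion carbon C3 may migrate in place of C6. Fallback: from 13, K2CO3 in MeOH gives the ketone F1. Ethyl diazoacetate with BF3·OEt2 homologates it by one carbon (the less substituted C6 migrates) to the seven-membered β-keto ester F2, whose ester carbon becomes C9. The dianion of F2 (two equivalents of LDA) is acetylated at C3 with N-methoxy-N-methylacetamide, anti to the isopropenyl group, to give the acetyl keto ester F3. NaH then induces a Claisen condensation of the acetyl methyl group onto the ester, which closes ring A and returns to the route at 16.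

Step 14 (peroxidation cascade). The tertiary peroxyl radical may be intercepted by the cobalt hydride and silane before it adds to the prenyl double bond, so that ring closure does not occur. Fallback: from 22, the hydroperoxysilylation is run to the open-chain silyl peroxide F7, and acidic methanolysis gives the tertiary hydroperoxide F8. The peroxyl radical is then generated with no reductant present, by hydrogen abstraction with tert-butoxyl radicals from di-tert-butyl hyponitrite under O2 in benzene. The 7-exo cyclisation and O2 capture then propagate a chain that ends at hydroperoxide 24, where the route is rejoined before the phosphine reduction of step 15.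

**Further compounds**

F1 | step 9 | (5S)-2-prenyl-3-isopropenyl-5-{2-[(triethylsilyl)oxy]propan-2-yl}cyclohexan-1-one (3,5-trans, C2 epimers) | O=C1C[C@@H](C(C)(C)O[Si](CC)(CC)CC)C[C@H](C(C)=C)C1CC=C(C)C
F2 | step 9 | ethyl 3-prenyl-2-oxo-4-isopropenyl-6-{2-[(triethylsilyl)oxy]propan-2-yl}cycloheptane-1-carboxylate (epimers at C1 and C3) | CCOC(=O)C1C[C@@H](C(C)(C)O[Si](CC)(CC)CC)C[C@H](C(C)=C)C(CC=C(C)C)C1=O
F3 | step 9 | ethyl 3-acetyl-3-prenyl-2-oxo-4-isopropenyl-6-{2-[(triethylsilyl)oxy]propan-2-yl}cycloheptane-1-carboxylate | CCOC(=O)C1C[C@@H](C(C)(C)O[Si](CC)(CC)CC)C[C@H](C(C)=C)[C@@](CC=C(C)C)(C(C)=O)C1=O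
F4 | step 12 | 6-geranyl-4-(2-hydroxypropan-2-yl)-7-methoxy-1-prenyl-2-isopropenylbicyclo[4.3.1]dec-7-ene-9,10-dione | COC1=CC(=O)[C@]2(CC=C(C)C)[C@@H](C(C)=C)C[C@H](C(C)(C)O)C[C@@]1(C/C=C(C)/CCC=C(C)C)C2=O
F5 | step 12 | 6-geranyl-7-methoxy-1-prenyl-2,4-diisopropenylbicyclo[4.3.1]dec-7-ene-9,10-dione | COC1=CC(=O)[C@]2(CC=C(C)C)[C@@H](C(C)=C)C[C@H](C(C)=C)C[C@@]1(C/C=C(C)/CCC=C(C)C)C2=O
F6 | step 12 | 6-geranyl-1-prenyl-2,4-diisopropenylbicyclo[4.3.1]decane-7,9,10-trione | O=C1CC(=O)[C@]2(CC=C(C)C)[C@@H](C(C)=C)C[C@H](C(C)=C)C[C@@]1(C/C=C(C)/CCC=C(C)C)C2=O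
F7 | step 14 | 1-benzoyl cage trione with C11 2-(triethylsilylperoxy)propan-2-yl group (open chain, C3 prenyl intact) | CC(C)=CCC/C(C)=C/C[C@]12C[C@@H]3C[C@H](C(C)(C)OO[Si](CC)(CC)CC)[C@](CC=C(C)C)(C1=O)C(=O)[C@](C(=O)c1ccccc1)(C2=O)C3(C)C
F8 | step 14 | 1-benzoyl cage trione with C11 2-hydroperoxypropan-2-yl group (open chain, C3 prenyl intact) | CC(C)=CCC/C(C)=C/C[C@]12C[C@@H]3C[C@H](C(C)(C)OO)[C@](CC=C(C)C)(C1=O)C(=O)[C@](C(=O)c1ccccc1)(C2=O)C3(C)C
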